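## Retrosynthetic overview

1. Drimane numbering is used: ring A = C1–C5 + C10, ring B = C5–C10, C11 = benzylic CH2, C12 = methyl on C8. The last bonds are aryl–C11 (B-alkyl Suzuki–Miyaura coupling of the 9-BBN adduct of diene 11 with aryl bromide 14; the hydroboration sets C9) and C9=C11 (Wittig reaction on enone 10).
2. Ring A is annulated onto ring B in one flask: C3–C4 by HAT-initiated radical addition to vinyltriphenylphosphonium, then ring closure at C1=C2 by intramolecular Wittig reaction of the resulting ylide with the C1 aldehyde. The C1=C2 alkene is hydrogenated afterwards.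
3. Ring B, C12, the C7=C8 alkene and the C5 stereocentre are bought as (R)-carvone. C10 is made quaternary by α′-methylation, then hydroxymethylation anti to the isopropenyl group, so that C1 enters trans to the C4 branch (trans ring fusion).
4. Enabling feature: ring B with C12 and C4 plus its two methyls is a p-menthane unit. C4 (quaternary, gem-dimethyl, bonded to C5) is exactly the tertiary radical formed by hydrogen-atom transfer to the isopropenyl group of carvone, and the fully substituted C10 makes the C1 aldehyde non-enolizable and holds it next to the C4 branch.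
5. Order of ring formation: ring B (chiral pool), then ring A (key step); the arene ring is bought as methyl 2,3,4-trihydroxybenzoate and attached last.

Key step: step 4

Remark on the chemistry: α/β refer to the usual drawing with the C10 methyl β; compound 3 is carried on as its mixture of epimers at the methyl-bearing carbon, because step 2 destroys that centre.

## Route

Step 1
Reactants: 1 (R)-(−)-carvone
Product: 3 trans-6-methylcarvone [(5R,6S)-2,6-dimethyl-5-(prop-1-en-2-yl)cyclohex-2-en-1-one], via lithium dienolate 2 (not isolated)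
Conditions: LiN(iPr)2 (commercial LDA solution), THF, −78 °C; MeI, −78 → −20 °C
Reagents that add atoms: iodomethane, CI
Why: Kinetic deprotonation of the cross-conjugated enone at the α′-CH2 (the future C10) and C-methylation of the lithium dienolate (enolate alkylation) should install the C10 methyl; the configuration of the new centre is irrelevant because both epimers give the same enolate in step 2.

Step 2
Reactants: 3 trans-6-methylcarvone (epimer mixture)
Product: 5 (5S,6R)-6-(hydroxymethyl)-2,6-dimethyl-5-(prop-1-en-2-yl)cyclohex-2-en-1-one, via lithium dienolate 4 (not isolated)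
Conditions: LiN(iPr)2 (commercial LDA solution), THF, −78 °C; CH2O (gas, from cracked paraformaldehyde), −78 °C; AcOH quench at −78 °C
Reagents that add atoms: formaldehyde, C=O
Why: Deprotonation at the only remaining α′-hydrogen gives the tetrasubstituted enolate 4, and its aldol reaction with monomeric formaldehyde (hydroxymethylation) should create the quaternary C10 by attack on the face anti to the adjacent C5 isopropenyl group, placing C1 trans to the C4 branch and the methyl cis to it, as the trans ring fusion requires.

Step 3
Reactants: 5 (5S,6R)-6-(hydroxymethyl)-2,6-dimethyl-5-(prop-1-en-2-yl)cyclohex-2-en-1-one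
Product: 6 (1R,6S)-1,3-dimethyl-2-oxo-6-(prop-1-en-2-yl)cyclohex-3-ene-1-carbaldehyde
Conditions: Dess–Martin periodinane, CH2Cl2, 0 °C → rt
Reagents that add atoms: none
Why: Dess–Martin oxidation of the neopentyl primary alcohol under neutral conditions should give the aldehyde without retro-aldol loss of C1; the aldehyde has no α-hydrogen, so it can neither enolize nor epimerize.

Step 4
Reactants: 6 (1R,6S)-1,3-dimethyl-2-oxo-6-(prop-1-en-2-yl)cyclohex-3-ene-1-carbaldehyde
Product: 9 (4aS,8aS)-2,5,5,8a-tetramethyl-4a,5,6,8a-tetrahydronaphthalen-1(4H)-one, via phosphonium bromide 7 (not isolated), via phosphorus ylide 8 (not isolated)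
Conditions: vinyltriphenylphosphonium bromide (1.2 equiv), Fe(acac)3 (30 mol%), PhSiH3 (2.5 equiv), EtOH/ethylene glycol, 60 °C; evaporate, triturate with Et2O; then KOtBu (1.2 equiv), THF (0.01 M), 0 °C → rt
Reagents that add atoms: vinyltriphenylphosphonium bromide, C=C[P+](c1ccccc1)(c1ccccc1)c1ccccc1.[Br-]
Why: Proposed new method: an iron hydride formed from Fe(acac)3 and PhSiH3 transfers a hydrogen atom to the CH2 terminus of the isopropenyl group of 6, the tertiary C4 radical adds to the cationic acceptor vinyltriphenylphosphonium (forming C3–C4), and reduction by divalent iron plus protonation by ethanol gives phosphonium salt 7; KOtBu then forms ylide 8, whose carbon C2 attacks the C1 aldehyde and expels Ph3PO to give the C1=C2 alkene. The closest known reaction types are the iron-hydride reductive coupling of donor alkenes with electron-poor alkenes (HAT-initiated Giese addition, which is selective for the isopropenyl group of carvone-type enones and tolerates aldehydes), radical additions to vinylphosphonium salts followed by Wittig olefination, and the Schweizer annulation in which a nucleophile adds to a vinylphosphonium salt and the ylide closes a ring; new is their merger with a tertiary carbon radical in the role of the nucleophile. Ring A is closed by a 6-exo-trig attack of the ylide carbon on the formyl carbon (intramolecular Wittig reaction), which can only give the cis ring alkene. No stereocentre is formed: C5 and C10 are already in place, and because the C4 branch on C5 and the formyl group on C10 are trans, both equatorial on ring B, the new ring should be trans-fused. The step needs HAT to the electron-rich 1,1-disubstituted alkene and not to the conjugated trisubstituted C7=C8 alkene (secured by substitution pattern and radical stability), intermolecular capture of the C4 radical (it has no 5- or 6-membered cyclization path to the enone or the formyl group), and ylide attack at the aldehyde only (the C9 ketone is hindered and its olefination by C2 would give a bridgehead alkene).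

Step 5
Reactants: 9 (4aS,8aS)-2,5,5,8a-tetramethyl-4a,5,6,8a-tetrahydronaphthalen-1(4H)-one
Product: 10 (4aS,8aS)-2,5,5,8a-tetramethyl-4a,5,6,7,8,8a-hexahydronaphthalen-1(4H)-one
Conditions: H2 (1 atm), RhCl(PPh3)3 (5 mol%), benzene/EtOH, rt
Reagents that add atoms: none
Why: Homogeneous hydrogenation with RhCl(PPh3)3 should reduce the cis-disubstituted C1=C2 alkene and leave the conjugated trisubstituted C7=C8 enone alkene, the same selectivity that converts carvone into carvotanacetone; no stereocentre is formed.

Step 6
Reactants: 10 (4aS,8aS)-2,5,5,8a-tetramethyl-4a,5,6,7,8,8a-hexahydronaphthalen-1(4H)-one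
Product: 11 drima-7,9(11)-diene [(4aS,8aS)-2,5,5,8a-tetramethyl-1-methylidene-1,4,4a,5,6,7,8,8a-octahydronaphthalene]
Conditions: Ph3PCH3Br, KOtBu, toluene, 90 °C
Reagents that add atoms: methyltriphenylphosphonium bromide, C[P+](c1ccccc1)(c1ccccc1)c1ccccc1.[Br-]
Why: Wittig methylenation with the ylide generated by KOtBu at elevated temperature is the standard answer to hindered α-quaternary ketones and should convert the C9 carbonyl into the C9=C11 methylidene; no stereocentre is formed.

Step 7
Reactants: 12 methyl 2,3,4-trihydroxybenzoate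
Product: 13 methyl 2,3,4-tris(methoxymethoxy)benzoate
Conditions: MOMCl (4.5 equiv), iPr2NEt, CH2Cl2, 0 → 40 °C
Reagents that add atoms: chloromethyl methyl ether, COCCl
Why: O-Alkylation of the three phenols with chloromethyl methyl ether (MOM acetal protection) should mask the acidic, oxidation-prone pyrogallol for the basic cross-coupling.

Step 8
Reactants: 13 methyl 2,3,4-tris(methoxymethoxy)benzoate
Product: 14 methyl 5-bromo-2,3,4-tris(methoxymethoxy)benzoate
Conditions: NBS, MeCN, 0 °C → rt
Reagents that add atoms: N-bromosuccinimide, O=C1CCC(=O)N1Br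
Why: Electrophilic aromatic bromination should occur at C5, the position para to the C2 oxygen, ortho to the C4 oxygen and meta to the ester, as with the analogous trimethoxybenzoate.

Step 9
Reactants: 11 drima-7,9(11)-diene; 14 methyl 5-bromo-2,3,4-tris(methoxymethoxy)benzoate
Product: 16 methyl 2,3,4-tris(methoxymethoxy)-5-{[(1S,4aS,8aS)-2,5,5,8a-tetramethyl-1,4,4a,5,6,7,8,8a-octahydronaphthalen-1-yl]methyl}benzoate, via B-alkyl-9-BBN 15 (not isolated)
Conditions: 9-BBN, THF, 65 °C; then 14, Pd(dppf)Cl2 (5 mol%), K3PO4 (3 M aq), THF/DMF, 60 °C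
Reagents that add atoms: none
Why: 9-BBN should hydroborate only the 1,1-disubstituted exocyclic C9=C11 alkene, with boron on C11 and hydrogen delivered to C9 from the α face opposite the axial C10 methyl (this sets C9 with the CH2 group β, equatorial), and the resulting borane 15 is then joined to 14 by B-alkyl Suzuki–Miyaura coupling.

Step 10
Reactants: 16 methyl 2,3,4-tris(methoxymethoxy)-5-{[(1S,4aS,8aS)-2,5,5,8a-tetramethyl-1,4,4a,5,6,7,8,8a-octahydronaphthalen-1-yl]methyl}benzoate
Product: 17 methyl 2,3,4-trihydroxy-5-{[(1S,4aS,8aS)-2,5,5,8a-tetramethyl-1,4,4a,5,6,7,8,8a-octahydronaphthalen-1-yl]methyl}benzoate (CNP0185238.1)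
Conditions: HCl (0.5 M in MeOH), argon, 0 °C → rt
Reagents that add atoms: none
Why: Acid-catalysed acetal exchange with methanol should remove the three MOM groups under conditions too mild to protonate the trisubstituted C7=C8 alkene, and the methyl ester is unchanged in methanol; no stereocentre is touched.

## Compound list

1 | (R)-(−)-carvone | O=C1C(C)=CC[C@@H](C(C)=C)C1 | starting material
2 | lithium dienolate of carvone | CC1=CC[C@@H](C(C)=C)C=C1O[Li] | intermediate (not isolated)
3 | trans-6-methylcarvone, (5R,6S)-2,6-dimethyl-5-(prop-1-en-2-yl)cyclohex-2-en-1-one | O=C1C(C)=CC[C@@H](C(C)=C)[C@@H]1C | intermediate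
4 | lithium dienolate of 6-methylcarvone | CC1=CC[C@@H](C(C)=C)C(C)=C1O[Li] | intermediate (not isolated)
5 | (5S,6R)-6-(hydroxymethyl)-2,6-dimethyl-5-(prop-1-en-2-yl)cyclohex-2-en-1-one | O=C1C(C)=CC[C@@H](C(C)=C)[C@]1(C)CO | intermediate
6 | (1R,6S)-1,3-dimethyl-2-oxo-6-(prop-1-en-2-yl)cyclohex-3-ene-1-carbaldehyde | O=C1C(C)=CC[C@@H](C(C)=C)[C@]1(C)C=O | intermediate
7 | {3-[(1S,2R)-2-formyl-2,4-dimethyl-3-oxocyclohex-4-en-1-yl]-3-methylbutyl}triphenylphosphonium bromide | O=C1C(C)=CC[C@@H](C(C)(C)CC[P+](c2ccccc2)(c2ccccc2)c2ccccc2)[C@]1(C)C=O.[Br-] | intermediate (not isolated)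
8 | (1R,6S)-1,3-dimethyl-6-[2-methyl-4-(triphenyl-λ5-phosphanylidene)butan-2-yl]-2-oxocyclohex-3-ene-1-carbaldehyde (ylide) | O=C1C(C)=CC[C@@H](C(C)(C)CC=P(c2ccccc2)(c2ccccc2)c2ccccc2)[C@]1(C)C=O | intermediate (not isolated)
9 | (4aS,8aS)-2,5,5,8a-tetramethyl-4a,5,6,8a-tetrahydronaphthalen-1(4H)-one (trans-fused, 10β-methyl, 5α-H) | O=C1C(C)=CC[C@H]2C(C)(C)CC=C[C@]12C | intermediate
10 | (4aS,8aS)-2,5,5,8a-tetramethyl-4a,5,6,7,8,8a-hexahydronaphthalen-1(4H)-one | O=C1C(C)=CC[C@H]2C(C)(C)CCC[C@]12C | intermediate
11 | drima-7,9(11)-diene, (4aS,8aS)-2,5,5,8a-tetramethyl-1-methylidene-1,4,4a,5,6,7,8,8a-octahydronaphthalene | C=C1C(C)=CC[C@H]2C(C)(C)CCC[C@]12C | intermediate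
12 | methyl 2,3,4-trihydroxybenzoate | COC(=O)c1ccc(O)c(O)c1O | starting material
13 | methyl 2,3,4-tris(methoxymethoxy)benzoate | COC(=O)c1ccc(OCOC)c(OCOC)c1OCOC | intermediate
14 | methyl 5-bromo-2,3,4-tris(methoxymethoxy)benzoate | COC(=O)c1cc(Br)c(OCOC)c(OCOC)c1OCOC | intermediate
15 | 9-{[(1S,4aS,8aR)-2,5,5,8a-tetramethyl-1,4,4a,5,6,7,8,8a-octahydronaphthalen-1-yl]methyl}-9-borabicyclo[3.3.1]nonane | C(B1C2CCCC1CCC2)[C@H]1C(C)=CC[C@H]2C(C)(C)CCC[C@]12C | intermediate (not isolated)
16 | methyl 2,3,4-tris(methoxymethoxy)-5-{[(1S,4aS,8aS)-2,5,5,8a-tetramethyl-1,4,4a,5,6,7,8,8a-octahydronaphthalen-1-yl]methyl}benzoate | COC(=O)c1cc(C[C@H]2C(C)=CC[C@H]3C(C)(C)CCC[C@]23C)c(OCOC)c(OCOC)c1OCOC | intermediate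
17 | methyl 2,3,4-trihydroxy-5-{[(1S,4aS,8aS)-2,5,5,8a-tetramethyl-1,4,4a,5,6,7,8,8a-octahydronaphthalen-1-yl]methyl}benzoate (CNP0185238.1) | COC(=O)c1cc(C[C@H]2C(C)=CC[C@H]3C(C)(C)CCC[C@]23C)c(O)c(O)c1O | target

## Step count and risks

Total step count: 10. Longest linear sequence: 8 steps (steps 1–6, 9 and 10); the two-step arene branch (steps 7 and 8) joins at step 9.

Steps most likely to fail:

**Step 4 (Proposed new method).** Three processes may compete. The tertiary radical may be reduced before it meets the acceptor (net hydrogenation of the isopropenyl group). The aldehyde may be hydrosilylated under the iron/silane conditions. In the base stage, the formyl group may be lost (retro-Claisen cleavage), or ylides from leftover phosphonium salt may olefinate intermolecularly. The fallback uses only known reaction types and still closes ring A at C1–C2, now by ring-closing metathesis. It sets out from 6: chemoselective Wittig methylenation of the aldehyde (Ph3P=CH2, THF, −78 → 0 °C) would give (5S,6S)-6-ethenyl-2,6-dimethyl-5-(prop-1-en-2-yl)cyclohex-2-en-1-one F1. Markovnikov addition of HBr in AcOH at 0 °C to the isopropenyl group would give the tertiary bromide (5R,6S)-5-(2-bromopropan-2-yl)-6-ethenyl-2,6-dimethylcyclohex-2-en-1-one F2. Keck radical allylation (allyltributylstannane, AIBN, benzene, 80 °C) would give (5S,6S)-6-ethenyl-2,6-dimethyl-5-(2-methylpent-4-en-2-yl)cyclohex-2-en-1-one F3. Ring-closing metathesis of the vinyl and allyl groups (second-generation Grubbs catalyst, CH2Cl2, 40 °C) comes back to the route at 9.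

**Step 9.** The hindered, β-branched alkylborane may transmetalate slowly, so that β-hydride elimination and protodeboronation outrun the coupling; the hydroboration may also discriminate the two faces of C9 incompletely. The fallback separates the two events and replaces boron by zinc. It sets out from 11: hydroboration–oxidation (9-BBN, THF; then NaOH, H2O2) would give drimenol F4, where any C9 epimer can be removed by chromatography. Appel iodination (I2, PPh3, imidazole, CH2Cl2) would give (1S,4aS,8aS)-1-(iodomethyl)-2,5,5,8a-tetramethyl-1,4,4a,5,6,7,8,8a-octahydronaphthalene F5. Zinc insertion (Zn dust, LiCl, THF) would give the corresponding alkylzinc iodide F6. Negishi coupling with 14 (Pd(OAc)2, SPhos, THF, 50 °C) comes back to the route at 16.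

**Step 2.** The very small electrophile may discriminate the enolate faces poorly, and retro-aldol release of formaldehyde may occur on warming or work-up. The fallback replaces the reversible aldol reaction by an irreversible alkylation with a bulkier electrophile. It sets out from 3: enolate 4 (LiN(iPr)2, THF, −78 °C) would be alkylated with (4-methoxybenzyloxy)methyl chloride to give (5S,6R)-6-{[(4-methoxyphenyl)methoxy]methyl}-2,6-dimethyl-5-(prop-1-en-2-yl)cyclohex-2-en-1-one F7. Oxidative removal of the 4-methoxybenzyl group (DDQ, CH2Cl2/H2O, 0 °C) comes back to the route at 5.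

Further compounds
F1 | step 4 | (5S,6S)-6-ethenyl-2,6-dimethyl-5-(prop-1-en-2-yl)cyclohex-2-en-1-one | O=C1C(C)=CC[C@@H](C(C)=C)[C@]1(C)C=C
F2 | step 4 | (5R,6S)-5-(2-bromopropan-2-yl)-6-ethenyl-2,6-dimethylcyclohex-2-en-1-one | O=C1C(C)=CC[C@@H](C(C)(C)Br)[C@]1(C)C=C
F3 | step 4 | (5S,6S)-6-ethenyl-2,6-dimethyl-5-(2-methylpent-4-en-2-yl)cyclohex-2-en-1-one | O=C1C(C)=CC[C@@H](C(C)(C)CC=C)[C@]1(C)C=C
F4 | step 9 | drimenol, [(1S,4aS,8aS)-2,5,5,8a-tetramethyl-1,4,4a,5,6,7,8,8a-octahydronaphthalen-1-yl]methanol | OC[C@H]1C(C)=CC[C@H]2C(C)(C)CCC[C@]12C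
F5 | step 9 | (1S,4aS,8aS)-1-(iodomethyl)-2,5,5,8a-tetramethyl-1,4,4a,5,6,7,8,8a-octahydronaphthalene | IC[C@H]1C(C)=CC[C@H]2C(C)(C)CCC[C@]12C
F6 | step 9 | {[(1S,4aS,8aS)-2,5,5,8a-tetramethyl-1,4,4a,5,6,7,8,8a-octahydronaphthalen-1-yl]methyl}zinc iodide | I[Zn]C[C@H]1C(C)=CC[C@H]2C(C)(C)CCC[C@]12C
F7 | step 2 | (5S,6R)-6-{[(4-methoxyphenyl)methoxy]methyl}-2,6-dimethyl-5-(prop-1-en-2-yl)cyclohex-2-en-1-one | O=C1C(C)=CC[C@@H](C(C)=C)[C@]1(C)COCc1ccc(OC)cc1
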